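**Strategy.** Agrimol C is cut at its two methylene bridges into butyrylphloroglucinol (central ring B) and two copies of side ring A. Ring A is not made by substituting an arene. Its six carbons are assembled in one Diels–Alder/aromatisation: C6′–C1′–C2′–C3′ (with the C3′ methyl) comes from a 1-methoxy-1,3-bis(trimethylsilyloxy)penta-1,3-diene, and C4′(OMe)–C5′(butyryl) from 1-methoxyhex-1-yn-3-one. That single operation forms C3′–C4′ and C5′–C6′, fixes the C4′ methyl ether ortho to the ketone, frees the C2′ and C6′ hydroxyls, and leaves C1′ as the only unsubstituted ring carbon. C1′ then attacks a bis-Mannich base of ring B.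

Key step: step 5

Assumption (chemistry): enol ether 8 and diene 9 are drawn as the isomers expected to predominate (E for 8; 1Z,3Z for 9). Other geometric isomers are expected to converge on the same arene, because the geometry of 8 is erased in step 4 and both sp3 centres of the cycloadduct vanish on aromatisation.

**Route**

Step 1
Reactants: 1 butanoyl chloride
Product: 2 N-methoxy-N-methylbutanamide
Conditions: MeNHOMe·HCl, K2CO3, H2O/CH2Cl2, 0 °C → rt
Reagents that add atoms: N,O-dimethylhydroxylamine hydrochloride, CNOC.Cl
Why: Schotten–Baumann N-acylation of the hydroxylamine by the acid chloride is fast under biphasic carbonate buffering and gives the Weinreb amide, an acyl donor that stops at the ketone stage in step 2.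

Step 2
Reactants: 3 2-chloro-1,1-dimethoxyethane; 2 N-methoxy-N-methylbutanamide
Product: 6 1-methoxyhex-1-yn-3-one, via lithium methoxyacetylide 4 (not isolated), via tetrahedral lithium alkoxide 5 (not isolated)
Conditions: LiNEt2 (3.0 equiv per 3; from Et2NH, n-BuLi), THF, 0 °C; then 2, −78 → −20 °C; inverse quench into ice-cold 1 M HCl/Et2O, rapid separation
Reagents that add atoms: none
Why: Twofold base-induced elimination (methanol, then HCl) and deprotonation of the chloroacetal is the standard entry to lithium alkoxyacetylides, and acylation with a Weinreb amide (instead of the acid chloride, which the liberated diethylamine would consume) stops at the chelated adduct 5, which releases the ynone only in the cold acidic quench that simultaneously ties up both amines as salts so that they cannot add to the push–pull triple bond.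

Step 3
Reactants: 7 methyl 3-oxopentanoate
Product: 8 methyl (E)-3-(trimethylsilyloxy)pent-2-enoate
Conditions: TMSCl, Et3N, hexane, rt, 48 h; filtration under Ar, distillation
Reagents that add atoms: chlorotrimethylsilane, C[Si](C)(C)Cl
Why: Soft enolisation and O-silylation of the β-keto ester with TMSCl/Et3N gives the conjugated silyl enol ether at the ketone oxygen, the usual first stage in making 1-alkoxy-1,3-bis(silyloxy)dienes.

Step 4
Reactants: 8 methyl (E)-3-(trimethylsilyloxy)pent-2-enoate
Product: 9 (1Z,3Z)-1-methoxy-1,3-bis(trimethylsilyloxy)penta-1,3-diene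
Conditions: LiN(i-Pr)2 (LDA, commercial solution), THF, −78 °C; TMSCl, −78 °C → rt; hexane, filtration under Ar; used directly
Reagents that add atoms: chlorotrimethylsilane, C[Si](C)(C)Cl
Why: Kinetic γ-deprotonation of the silyloxy enoate gives the extended ester dienolate, which silylates on oxygen to the ketene acetal (the standard second stage of bis(silyloxy)diene synthesis); no stereocentre is formed.

Step 5
Reactants: 9 (1Z,3Z)-1-methoxy-1,3-bis(trimethylsilyloxy)penta-1,3-diene; 6 1-methoxyhex-1-yn-3-one
Product: 12 1-(4,6-dihydroxy-2-methoxy-3-methylphenyl)butan-1-one, via cyclohexadiene cycloadduct 10 (not isolated), via bis(trimethylsilyl) aryl ether 11 (not isolated)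
Conditions: 9 (1.5 equiv), toluene (1 M), 25 → 80 °C, Ar, no Lewis acid; then 1 M HCl, THF, 0 °C → rt
Reagents that add atoms: none
Why: Proposed new method: the electron-rich diene 9 should add through its methyl-bearing terminus (the most nucleophilic carbon, vinylogous to the ketene acetal) to the methoxy-bearing β-carbon of the push–pull ynone 6, and the ketene acetal carbon then bonds to the acyl-bearing α-carbon in a concerted but strongly asynchronous, suprafacial (4π+2π) closure of six-membered ring A (C3′–C4′ and C5′–C6′ formed; in the stepwise limit the allenolate carbon closes onto the silyloxy-stabilised cation). The 1,4-cyclohexadiene 10 carries a mixed O-methyl O-silyl ketal at C6′ and a hydrogen at C3′, so 1,4-loss of methanol aromatises it to 11 and dilute acid then removes both silyl groups. The closest known reaction type is the Diels–Alder/aromatisation of 1-alkoxy-1,3-bis(silyloxy)-1,3-dienes with acetylenic ketones and esters, which gives resorcinol derivatives in the same regiochemical sense, whereas a 1-alkoxyalkynyl ketone has not been used as the 2π partner. No stereocentre survives, since the two sp3 centres of 10 are destroyed on aromatisation. The step needs regioselectivity and periselectivity: the former is secured by matching the nucleophilic diene terminus with the β-carbon of the ynone (the only carbon at which an ynone accepts a nucleophile), the latter by running the reaction thermally without a Lewis acid, which would favour Mukaiyama–Michael/aldol (3+3) closure onto the ketone carbonyl. The methyl ynol ether is retained by design because it cannot fragment to a ketene by retro-ene loss of an alkene on heating and because its methoxy group becomes the C4′ ether of the target.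

Step 6
Reactants: 13 1-(2,4,6-trihydroxyphenyl)butan-1-one (butyrylphloroglucinol)
Product: 14 1-[3,5-bis[(dimethylamino)methyl]-2,4,6-trihydroxyphenyl]butan-1-one
Conditions: Me2NH (40% aq., 2.5 equiv), HCHO (37% aq., 2.3 equiv), EtOH, 0 °C → rt; 13 added slowly to the premixed reagents; precipitate filtered
Reagents that add atoms: formaldehyde, C=O; dimethylamine, CNC
Why: In this phenolic Mannich reaction the two equivalent free ring carbons C3 and C5 of the acylphloroglucinol each take up one Me2NCH2 group from the preformed aminol/iminium, and excess reagent with inverse addition suppresses methylene-bis dimer formation.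

Step 7
Reactants: 14 1-[3,5-bis[(dimethylamino)methyl]-2,4,6-trihydroxyphenyl]butan-1-one; 12 1-(4,6-dihydroxy-2-methoxy-3-methylphenyl)butan-1-one (2.4 equiv)
Product: 16 Agrimol C, via mono-bridged Mannich base 15 (not isolated)
Conditions: 1,4-dioxane, 90 °C, Ar sweep to carry off Me2NH; excess 12 recovered
Reagents that add atoms: none
Why: On heating, each ortho-hydroxybenzylamine unit of 14 expels dimethylamine to give an o-quinone methide that is captured in a Friedel–Crafts-type conjugate C-alkylation by C1′ of 12, its only unsubstituted ring carbon (flanked by two hydroxyls), so two successive alkylations via 15 can only give the C3/C5 bis-methylene-bridged trimer; this Mannich-base alkylation is a standard way to methylene-bridged acylphloroglucinols and creates no stereocentre.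

**Compound list**

1 | butanoyl chloride | CCCC(=O)Cl | starting material
2 | N-methoxy-N-methylbutanamide | CCCC(=O)N(C)OC | intermediate
3 | 2-chloro-1,1-dimethoxyethane | COC(CCl)OC | starting material
4 | lithium methoxyacetylide (methoxyethynyllithium) | [Li]C#COC | intermediate
5 | lithium 1-methoxy-3-[methoxy(methyl)amino]hex-1-yn-3-olate (racemic) | CCCC([O-])(C#COC)N(C)OC.[Li+] | intermediate
6 | 1-methoxyhex-1-yn-3-one | CCCC(=O)C#COC | intermediate
7 | methyl 3-oxopentanoate | CCC(=O)CC(=O)OC | starting material
8 | methyl (E)-3-(trimethylsilyloxy)pent-2-enoate | CC/C(O[Si](C)(C)C)=C\C(=O)OC | intermediate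
9 | (1Z,3Z)-1-methoxy-1,3-bis(trimethylsilyloxy)penta-1,3-diene | C/C=C(\O[Si](C)(C)C)/C=C(/OC)O[Si](C)(C)C | intermediate
10 | 1-[2,6-dimethoxy-3-methyl-4,6-bis(trimethylsilyloxy)cyclohexa-1,4-dien-1-yl]butan-1-one (racemic; configuration at the two sp3 ring carbons not defined, both are lost on aromatisation) | CCCC(=O)C1=C(OC)C(C)C(O[Si](C)(C)C)=CC1(OC)O[Si](C)(C)C | intermediate
11 | 1-[2-methoxy-3-methyl-4,6-bis(trimethylsilyloxy)phenyl]butan-1-one | CCCC(=O)c1c(O[Si](C)(C)C)cc(O[Si](C)(C)C)c(C)c1OC | intermediate
12 | 1-(4,6-dihydroxy-2-methoxy-3-methylphenyl)butan-1-one | CCCC(=O)c1c(O)cc(O)c(C)c1OC | intermediate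
13 | 1-(2,4,6-trihydroxyphenyl)butan-1-one (butyrylphloroglucinol) | CCCC(=O)c1c(O)cc(O)cc1O | starting material
14 | 1-[3,5-bis[(dimethylamino)methyl]-2,4,6-trihydroxyphenyl]butan-1-one | CCCC(=O)c1c(O)c(CN(C)C)c(O)c(CN(C)C)c1O | intermediate
15 | 1-[3-[(3-butanoyl-2,6-dihydroxy-4-methoxy-5-methylphenyl)methyl]-5-[(dimethylamino)methyl]-2,4,6-trihydroxyphenyl]butan-1-one | CCCC(=O)c1c(O)c(Cc2c(O)c(C)c(OC)c(C(=O)CCC)c2O)c(O)c(CN(C)C)c1O | intermediate
16 | Agrimol C, 1-[3,5-bis[(3-butanoyl-2,6-dihydroxy-4-methoxy-5-methylphenyl)methyl]-2,4,6-trihydroxyphenyl]butan-1-one (achiral) | CCCC(=O)c1c(O)c(Cc2c(O)c(C)c(OC)c(C(=O)CCC)c2O)c(O)c(Cc2c(O)c(C)c(OC)c(C(=O)CCC)c2O)c1O | target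

**Summary**

Total step count: 7 (steps 1–2 to the ynone, 3–4 to the diene, 5 key step, 6 bis-Mannich base, 7 union).
Longest linear sequence: 4 steps (7 → 8 → 9 → 12 → 16, i.e. steps 3, 4, 5, 7; the branch 1 → 2 → 6 → 12 → 16 is equally long).

**Steps most likely to fail**

Step 5 (proposed new method). The cycloaddition may stall, because the donor-substituted ynone is a weak 2π partner and the reacting diene terminus is substituted. It may also drift into Michael addition followed by aldol closure onto the ketone, or lose diene by protodesilylation before any C–C bond forms. The fallback uses known arene chemistry, sets out from 1 and returns at 12. Friedel–Crafts acylation of purchased 2,4,6-trihydroxytoluene with 1 (AlCl3, PhNO2, 60 °C) should give 1-(2,4,6-trihydroxy-3-methylphenyl)butan-1-one F1. MOMCl (2.1 equiv) with i-Pr2NEt in CH2Cl2 at 0 °C should protect the para hydroxyl and the less hindered ortho hydroxyl. The chelated hydroxyl wedged between the ketone and the methyl stays free, giving 1-[2-hydroxy-4,6-bis(methoxymethoxy)-3-methylphenyl]butan-1-one F2; any regioisomer is removed by chromatography. Methylation of the remaining hydroxyl (MeI, K2CO3, DMF, 50 °C) gives 1-[2-methoxy-4,6-bis(methoxymethoxy)-3-methylphenyl]butan-1-one F3. HCl in MeOH then removes both acetals and delivers 12.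

Step 2. The liberated amines may add to the ynone in conjugate fashion, the ynol ether may be hydrated during the quench, and the small volatile product may be lost on concentration. The fallback sets out from 3 and returns at 6, and avoids releasing the ynone in the presence of amines or aqueous acid. Lithium methoxyacetylide 4, generated as before, is added to purchased butanal (THF, −78 °C; neutral NH4Cl work-up) to give racemic 1-methoxyhex-1-yn-3-ol F4. This is oxidised under neutral conditions with activated MnO2 in CH2Cl2 at rt (filtration, careful concentration) to 6.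

Step 7. The quinone methide may self-condense, the second alkylation may stop at the mono-bridged stage, and the methylene bridges may exchange between rings under prolonged heating. The fallback reverses the roles of the partners, sets out from 12 and returns at 16. Aminomethylation of 12 at C1′ with Me2N=CH2+ I− (Eschenmoser's salt; CH2Cl2, 0 °C → rt, NaHCO3 work-up) should give 1-[3-[(dimethylamino)methyl]-2,4-dihydroxy-6-methoxy-5-methylphenyl]butan-1-one F5. Two equivalents of F5 are then heated with butyrylphloroglucinol 13 (dioxane, 90 °C), so that the more nucleophilic ring B is alkylated at C3 and C5 to give 16.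

**Further compounds**

F1 | step 5 | 1-(2,4,6-trihydroxy-3-methylphenyl)butan-1-one | CCCC(=O)c1c(O)cc(O)c(C)c1O
F2 | step 5 | 1-[2-hydroxy-4,6-bis(methoxymethoxy)-3-methylphenyl]butan-1-one | CCCC(=O)c1c(O)c(C)c(OCOC)cc1OCOC
F3 | step 5 | 1-[2-methoxy-4,6-bis(methoxymethoxy)-3-methylphenyl]butan-1-one | CCCC(=O)c1c(OC)c(C)c(OCOC)cc1OCOC
F4 | step 2 | 1-methoxyhex-1-yn-3-ol (racemic) | CCCC(O)C#COC
F5 | step 7 | 1-[3-[(dimethylamino)methyl]-2,4-dihydroxy-6-methoxy-5-methylphenyl]butan-1-one | CCCC(=O)c1c(O)c(CN(C)C)c(O)c(C)c1OC
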